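Ky, Ja, Ve.Ky and Ve.Ja always add up to the whole charge, so Ky can be bounded from the products.

the same everywhere: Ky 0.13 M; Ja 0.13 M; Ej 88 µM
- birch: Ve 2.2 equiv; Qi 0.23 mol%; run made earlier
- oak: Ve 2.2 equiv; Qi 0.35 mol%; run made earlier
- flask: Ve 2.20 equiv; Qi 0.46 mol%; time 25 min

| run | time / min | Ve.Ky / % | Ve.Ja / % |
|---|---|---|---|
| birch | 1.50 | 6 | 2 |
| birch | 5.00 | 9 | 1 |
| birch | 8.00 | 14 | 5 |
| birch | 15.0 | 22 | 0 |
| birch | 20.0 | 28 | 2 |
| birch | 25.0 | 33 | 6 |
| oak | 4.00 | 8 | 1 |
| oak | 8.00 | 19 | 0 |
| oak | 12.0 | 20 | 2 |
| oak | 15.0 | 23 | 2 |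
| oak | 20.0 | 33 | 0 |
| oak | 25.0 | 34 | 3 |

(each reading ± 2 percentage points)

1. Ve.Ky and Ve.Ja together, in percent of the Ky and Ja charged together, at 25 min
2. excess of Ve.Ky over Ve.Ja in the product at 25 min
3. whether the exchange between Ky and Ja keeps pace with the reaction: how far the product's excess at 25 min gets from its value without exchange to its value with instant exchange (above 80% keeps pace, below 20% hardly takes part, else lags behind)

- Ve is single-handed; Ky and Ja are mirror images of each other, charged as a racemate, each of them at the stated concentration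
- the numbers in the tables scatter with a standard deviation of 2 percentage points
- an excess is the difference of the two amounts in percent of their sum
- an excess is below zero if the other one leads
- the handed part of Ve does not stay in what it makes, so the products of the two hands are mirror images too

Without exchange (racemization), Ky stands at 0.5 minus Ve.Ky; with instant exchange, it holds an even split of the unreacted fraction. So define the refill share as how far Ky stands from the first bound to the second.

Now take the rate of Ve.Ky as proportional to Ve times Ky, and replace each curve by its mean. Pooling birch and oak, Ve.Ky reads 16.5% at 8.00 min, 22.5% at 15.0 min and 33.5% at 25.0 min. The mean rate from 15.0 min to 25.0 min is 0.533 of that before 8.00 min, while mean Ve falls by a factor 0.806, so mean Ky falls by a factor 0.662. Start from the midpoint of the early bounds, 43.8%, and neglect the small Ve.Ja. Late Ky then reads 29.0%, between 22.0% and 36.0%. That puts the refill share at 50.0%, give or take 37.7%. It lies above 20% and below 80%, so I commit to "lags behind", with Ve.Ky near 33.5%.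

The forecast says 41%, 83% and hardly takes part: “Nothing shows product passing the ceiling”.

The flask gives 37.2% and 83.6%, and its exchange lags behind, getting 48% of the way.

    Ve + Ky → Ve.Ky (k = 0.170 L mol⁻¹ min⁻¹)
    Qi → Ty (k = 0.00770 min⁻¹)
    Ve + Ja → Ve.Ja (k = 0.0120 L mol⁻¹ min⁻¹)
    Qi + Ej → Qi.Ej (k = 1.60 × 10⁵ L mol⁻¹ min⁻¹)
    Ky + Qi ⇌ Ja + Qi, rate k5*[Qi]*[Ky] forward; the back reaction follows from the equilibrium constant (k = 90.0 L mol⁻¹ min⁻¹)

In this flask at 25.0 min, Ve uses Ky at 0.85 of the rate of the forward step alone of Ky into Ja, but the backward turnover of that exchange stands at 127% of the forward one, so its net flow runs from Ja to Ky. Ky ends at 25.8% between 15.8% and 31.4%, a refill share of 63.8%, and the neighbour flask with 3.70 equiv of Ve, ending at 16.7% Ky, has 66.1%.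

(All runs stem from a simulated flask from invented constants, noise included.)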